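**Plan**
- Retrosynthetic cuts: C6–C(=O) (aryllithium plus a Weinreb cinnamamide), C2'=C3' of the prenyl group (Wittig), C3–C1' (cross-coupling at a C3 enol triflate), and removal of C4 from the pyran ring. This leads back to a 2,2-dimethylbenzofuran-3(2H)-one and to phloroglucinol.
- Forward, the hindered O1–C2(CH3)2 aryl ether is made first. It forms inside the five-membered ring O1–C2–C(=O)–C4a–C8a, where it closes easily and without a regiochemical issue.
- The pyran ring then arises by insertion of one carbon atom (the later C4) between the carbonyl carbon (the later C3) and C4a. The sequence is β-oxido carbenoid, 1,2-aryl shift, then trapping of the enolate as triflate.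
- Two features make this possible. C4a lies ortho, ortho and para to O1, O5 and O7 of the phloroglucinol ring, so it is an outstanding migrating carbon. C2 is quaternary, so no enolisation competes, only one enolate can form, and C3 is left as an sp2 handle where the side chain and the stereocentre are needed.
- C3 is the only stereocentre. It comes from an Ir-catalysed asymmetric hydrogenation of C3=C4. The E-enone geometry comes from a Horner–Wadsworth–Emmons reaction.
- End game: ester to aldehyde to prenyl, lithiation at C6 between OMOM and OMe, acylation, and removal of the MOM groups.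

Key step: step 5

Remark: the sense of induction in step 7 depends on the antipode of the N,P ligand. The antipode that delivers (3S)-12 is assumed.

**Step 1**
Reactants: 1 phloroglucinol; 2 2-bromo-2-methylpropanoyl bromide
Product: 4 4,6-dihydroxy-2,2-dimethyl-1-benzofuran-3(2H)-one, via bromo ketone 3 (not isolated)
Conditions: AlCl3, CH2Cl2–PhNO2, 0 to 40 °C; aq. HCl; crude product with NaOAc, EtOH, reflux
Reagents that add atoms: none
Why: Friedel–Crafts acylation of the threefold symmetric phloroglucinol has no regiochemical issue, and an ortho phenoxide of 3 then displaces the tertiary α-keto bromide in a 5-exo-tet O-alkylation that builds the hindered O–C(CH3)2 aryl ether at the outset.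

**Step 2**
Reactants: 4 4,6-dihydroxy-2,2-dimethyl-1-benzofuran-3(2H)-one
Product: 5 4-hydroxy-6-methoxy-2,2-dimethyl-1-benzofuran-3(2H)-one
Conditions: MeI (1.05 equiv), K2CO3 (1.0 equiv), acetone, rt
Reagents that add atoms: iodomethane, CI
Why: Williamson etherification with one equivalent of base takes the 6-OH, which is para to the carbonyl group and the more acidic one, while the 4-OH is held back by its hydrogen bond to C3=O.

**Step 3**
Reactants: 5 4-hydroxy-6-methoxy-2,2-dimethyl-1-benzofuran-3(2H)-one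
Product: 6 6-methoxy-4-(methoxymethoxy)-2,2-dimethyl-1-benzofuran-3(2H)-one
Conditions: NaH, DMF, 0 °C; MOMCl, 0 °C to rt
Reagents that add atoms: chloromethyl methyl ether, COCCl
Why: Standard MOM protection of the chelated phenol through its sodium salt gives a group that withstands the organolithium steps and later directs the lithiation to C6.

**Step 4**
Reactants: 6 6-methoxy-4-(methoxymethoxy)-2,2-dimethyl-1-benzofuran-3(2H)-one
Product: 7 rac-3-(dibromomethyl)-6-methoxy-4-(methoxymethoxy)-2,2-dimethyl-2,3-dihydro-1-benzofuran-3-ol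
Conditions: CH2Br2, LDA added to the mixture, THF, −90 to −78 °C; aq. NH4Cl
Reagents that add atoms: dibromomethane, BrCBr
Why: Dibromomethyllithium, made in the presence of the ketone, undergoes 1,2-addition to a carbonyl group that cannot enolise because C2 is quaternary; the new carbinol centre is racemic and is erased in step 5.

**Step 5**
Reactants: 7 rac-3-(dibromomethyl)-6-methoxy-4-(methoxymethoxy)-2,2-dimethyl-2,3-dihydro-1-benzofuran-3-ol
Product: 10 7-methoxy-5-(methoxymethoxy)-2,2-dimethyl-2H-chromen-3-yl trifluoromethanesulfonate, via beta-oxido carbenoid 8 (not isolated), via lithium enolate 9 (not isolated)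
Conditions: n-BuLi (2.2 equiv), THF, −78 to 0 °C; PhNTf2, −78 °C to rt; aq. NH4Cl
Reagents that add atoms: N-phenylbis(trifluoromethanesulfonimide), O=S(=O)(N(c1ccccc1)S(=O)(=O)C(F)(F)F)C(F)(F)F
Why: The first equivalent of n-BuLi makes the lithium alkoxide and the second exchanges one bromine for lithium to give the β-oxido carbenoid 8; on warming, the aryl carbon C3a (the later C4a) shifts from the carbinol carbon to the carbenoid carbon with loss of LiBr while the alkoxide folds down to the enolate 9, so that the five-membered ring O1–C2–C3–C3a–C7a takes up the carbenoid carbon as C4 and becomes the six-membered pyran ring. The closest known reaction type is the Taguchi–Nozaki one-carbon ring enlargement of cyclic ketones through dibromomethyl carbinols, a carbenoid relative of the Tiffeneau–Demjanov reaction. No ring is closed from an open chain: the ring grows by a 1,2-shift through a phenonium-like three-membered transition state, formally a 3-exo-tet attack of the ipso carbon on the C–Br carbon followed by cleavage of the old aryl–carbinol bond. No stereocentre is formed, and that of racemic 7 is erased as C3 becomes sp2. The step needs aryl over alkyl migration, which is secured because the migrating carbon lies ortho, ortho and para to three oxygen donors, whereas the rival C2 is a tertiary carbon that carries the electron-withdrawing ring oxygen. Because C2 is quaternary only one enolate can exist, so PhNTf2 fixes it as the C3 enol triflate 10 with the double bond at C3=C4.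

**Step 6**
Reactants: 10 7-methoxy-5-(methoxymethoxy)-2,2-dimethyl-2H-chromen-3-yl trifluoromethanesulfonate
Product: 11 ethyl [7-methoxy-5-(methoxymethoxy)-2,2-dimethyl-2H-chromen-3-yl]acetate
Conditions: BrZnCH2CO2Et (2 equiv), Pd(PPh3)4 (5 mol %), THF, 65 °C
Reagents that add atoms: (2-ethoxy-2-oxoethyl)zinc bromide, CCOC(=O)C[Zn]Br
Why: Negishi-type cross-coupling of a Reformatsky reagent with an alkenyl triflate joins C3 to C1' and leaves the double bond in the aryl-conjugated C3=C4 position.

**Step 7**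
Reactants: 11 ethyl [7-methoxy-5-(methoxymethoxy)-2,2-dimethyl-2H-chromen-3-yl]acetate
Product: 12 ethyl [(3S)-7-methoxy-5-(methoxymethoxy)-2,2-dimethyl-3,4-dihydro-2H-chromen-3-yl]acetate
Conditions: H2 (50 bar), [Ir(cod)(chiral N,P ligand of the PHOX or pyridine–phosphinite type)]BArF (1–2 mol %), CH2Cl2, rt
Reagents that add atoms: none
Why: Ir–N,P-catalysed asymmetric hydrogenation of a trisubstituted, aryl-conjugated cyclic olefin adds H2 syn to one face, the ligand telling the quaternary C2 from the CH2CO2Et arm, and so sets C3 (the (3S) descriptor of 12 is the same spatial arrangement as (3R) in the target, since C4 and the side chain change CIP rank after step 9).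

**Step 8**
Reactants: 12 ethyl [(3S)-7-methoxy-5-(methoxymethoxy)-2,2-dimethyl-3,4-dihydro-2H-chromen-3-yl]acetate
Product: 13 [(3S)-7-methoxy-5-(methoxymethoxy)-2,2-dimethyl-3,4-dihydro-2H-chromen-3-yl]acetaldehyde
Conditions: DIBAL-H (1.05 equiv), CH2Cl2, −78 °C; aq. Rochelle salt
Reagents that add atoms: none
Why: Partial ester reduction with DIBAL-H at low temperature stops at the aluminium hemiacetal, which gives the aldehyde on work-up, and C3 is β to the carbonyl group and cannot epimerise.

**Step 9**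
Reactants: 13 [(3S)-7-methoxy-5-(methoxymethoxy)-2,2-dimethyl-3,4-dihydro-2H-chromen-3-yl]acetaldehyde
Product: 14 (3R)-7-methoxy-5-(methoxymethoxy)-2,2-dimethyl-3-(3-methylbut-2-en-1-yl)-3,4-dihydro-2H-chromene
Conditions: i-PrPPh3I, n-BuLi, THF, 0 °C; then 13, −78 °C to rt
Reagents that add atoms: isopropyltriphenylphosphonium iodide, CC(C)[P+](c1ccccc1)(c1ccccc1)c1ccccc1.[I-]
Why: Wittig olefination with the non-stabilised isopropylidene ylide turns the aldehyde into the trisubstituted prenyl double bond, for which no E/Z issue exists.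

**Step 10**
Reactants: 15 2,4-dihydroxybenzaldehyde
Product: 16 2,4-bis(methoxymethoxy)benzaldehyde
Conditions: NaH (2.4 equiv), DMF, 0 °C; MOMCl (2.4 equiv), 0 °C to rt
Reagents that add atoms: chloromethyl methyl ether, COCCl
Why: Double MOM protection of the two phenols masks the acidic protons of ring B for the organolithium coupling.

**Step 11**
Reactants: 16 2,4-bis(methoxymethoxy)benzaldehyde; 17 diethyl {2-[methoxy(methyl)amino]-2-oxoethyl}phosphonate
Product: 18 (2E)-3-[2,4-bis(methoxymethoxy)phenyl]-N-methoxy-N-methylprop-2-enamide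
Conditions: NaH, THF, 0 °C to rt
Reagents that add atoms: none
Why: Horner–Wadsworth–Emmons olefination with a stabilised phosphonate anion gives the E-configured enamide.

**Step 12**
Reactants: 14 (3R)-7-methoxy-5-(methoxymethoxy)-2,2-dimethyl-3-(3-methylbut-2-en-1-yl)-3,4-dihydro-2H-chromene; 18 (2E)-3-[2,4-bis(methoxymethoxy)phenyl]-N-methoxy-N-methylprop-2-enamide
Product: 20 (2E)-3-[2,4-bis(methoxymethoxy)phenyl]-1-[(3R)-7-methoxy-5-(methoxymethoxy)-2,2-dimethyl-3-(3-methylbut-2-en-1-yl)-3,4-dihydro-2H-chromen-6-yl]prop-2-en-1-one, via C6 aryllithium 19 (not isolated)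
Conditions: n-BuLi (1.1 equiv), TMEDA, THF, 0 °C; then 18, −78 to 0 °C; aq. NH4Cl
Reagents that add atoms: none
Why: Directed ortho-metalation takes place at C6, the position flanked by OMOM (the stronger director) and OMe, and the aryllithium adds 1,2 to the Weinreb amide to give a chelated adduct that releases the E-enone only on work-up.

**Step 13**
Reactants: 20 (2E)-3-[2,4-bis(methoxymethoxy)phenyl]-1-[(3R)-7-methoxy-5-(methoxymethoxy)-2,2-dimethyl-3-(3-methylbut-2-en-1-yl)-3,4-dihydro-2H-chromen-6-yl]prop-2-en-1-one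
Product: 21 (2E)-3-(2,4-dihydroxyphenyl)-1-[(3R)-5-hydroxy-7-methoxy-2,2-dimethyl-3-(3-methylbut-2-en-1-yl)-3,4-dihydro-2H-chromen-6-yl]prop-2-en-1-one
Conditions: HCl (cat., aq.), MeOH, rt to 40 °C
Reagents that add atoms: none
Why: Acid-catalysed acetal exchange with methanol removes the three MOM groups under the mild conditions commonly used for prenylated 2'-hydroxychalcones, which should spare the prenyl group, the enone and the tertiary alkyl aryl ether.

**Compound list**
1 | phloroglucinol | Oc1cc(O)cc(O)c1 | starting material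
2 | 2-bromo-2-methylpropanoyl bromide | CC(C)(Br)C(=O)Br | starting material
3 | 2-bromo-2-methyl-1-(2,4,6-trihydroxyphenyl)propan-1-one | CC(C)(Br)C(=O)c1c(O)cc(O)cc1O | intermediate
4 | 4,6-dihydroxy-2,2-dimethyl-1-benzofuran-3(2H)-one | CC1(C)Oc2cc(O)cc(O)c2C1=O | intermediate
5 | 4-hydroxy-6-methoxy-2,2-dimethyl-1-benzofuran-3(2H)-one | COc1cc(O)c2C(=O)C(C)(C)Oc2c1 | intermediate
6 | 6-methoxy-4-(methoxymethoxy)-2,2-dimethyl-1-benzofuran-3(2H)-one | COCOc1cc(OC)cc2OC(C)(C)C(=O)c12 | intermediate
7 | rac-3-(dibromomethyl)-6-methoxy-4-(methoxymethoxy)-2,2-dimethyl-2,3-dihydro-1-benzofuran-3-ol | COCOc1cc(OC)cc2OC(C)(C)C(O)(C(Br)Br)c12 | intermediate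
8 | lithium alkoxide of the 3-[bromo(lithio)methyl] carbinol (β-oxido carbenoid) | COCOc1cc(OC)cc2OC(C)(C)C(O[Li])(C([Li])Br)c12 | intermediate
9 | lithium 7-methoxy-5-(methoxymethoxy)-2,2-dimethyl-2H-chromen-3-olate | COCOc1cc(OC)cc2OC(C)(C)C(O[Li])=Cc12 | intermediate
10 | 7-methoxy-5-(methoxymethoxy)-2,2-dimethyl-2H-chromen-3-yl trifluoromethanesulfonate | COCOc1cc(OC)cc2OC(C)(C)C(OS(=O)(=O)C(F)(F)F)=Cc12 | intermediate
11 | ethyl [7-methoxy-5-(methoxymethoxy)-2,2-dimethyl-2H-chromen-3-yl]acetate | CCOC(=O)CC1=Cc2c(OCOC)cc(OC)cc2OC1(C)C | intermediate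
12 | ethyl [(3S)-7-methoxy-5-(methoxymethoxy)-2,2-dimethyl-3,4-dihydro-2H-chromen-3-yl]acetate | COCOc1cc(OC)cc2c1C[C@@H](CC(=O)OCC)C(C)(C)O2 | intermediate
13 | [(3S)-7-methoxy-5-(methoxymethoxy)-2,2-dimethyl-3,4-dihydro-2H-chromen-3-yl]acetaldehyde | COCOc1cc(OC)cc2c1C[C@@H](CC=O)C(C)(C)O2 | intermediate
14 | (3R)-7-methoxy-5-(methoxymethoxy)-2,2-dimethyl-3-(3-methylbut-2-en-1-yl)-3,4-dihydro-2H-chromene | COCOc1cc(OC)cc2c1C[C@@H](CC=C(C)C)C(C)(C)O2 | intermediate
15 | 2,4-dihydroxybenzaldehyde | O=Cc1ccc(O)cc1O | starting material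
16 | 2,4-bis(methoxymethoxy)benzaldehyde | COCOc1ccc(C=O)c(OCOC)c1 | intermediate
17 | diethyl {2-[methoxy(methyl)amino]-2-oxoethyl}phosphonate | CCOP(=O)(CC(=O)N(C)OC)OCC | starting material
18 | (2E)-3-[2,4-bis(methoxymethoxy)phenyl]-N-methoxy-N-methylprop-2-enamide | COCOc1ccc(/C=C/C(=O)N(C)OC)c(OCOC)c1 | intermediate
19 | (3R)-6-lithio-7-methoxy-5-(methoxymethoxy)-2,2-dimethyl-3-(3-methylbut-2-en-1-yl)-3,4-dihydro-2H-chromene | COCOc1c([Li])c(OC)cc2c1C[C@@H](CC=C(C)C)C(C)(C)O2 | intermediate
20 | (2E)-3-[2,4-bis(methoxymethoxy)phenyl]-1-[(3R)-7-methoxy-5-(methoxymethoxy)-2,2-dimethyl-3-(3-methylbut-2-en-1-yl)-3,4-dihydro-2H-chromen-6-yl]prop-2-en-1-one | COCOc1ccc(/C=C/C(=O)c2c(OC)cc3c(c2OCOC)C[C@@H](CC=C(C)C)C(C)(C)O3)c(OCOC)c1 | intermediate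
21 | (2E)-3-(2,4-dihydroxyphenyl)-1-[(3R)-5-hydroxy-7-methoxy-2,2-dimethyl-3-(3-methylbut-2-en-1-yl)-3,4-dihydro-2H-chromen-6-yl]prop-2-en-1-one | COc1cc2c(c(O)c1C(=O)/C=C/c1ccc(O)cc1O)C[C@@H](CC=C(C)C)C(C)(C)O2 | target

Total step count: 13. Longest linear sequence: 11 (steps 1–9, 12, 13).

**Steps most likely to fail**

**Step 5 (with the addition of step 4 that feeds it).**
- Risk: the carbenoid may be protonated, or may close to a bromo epoxide, faster than the aryl group shifts. The 1,2-addition to the hindered, electron-rich ketone may also stall.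
- The fallback sets out from 6 and comes back at 10. It replaces the carbenoid by a cationoid semipinacol shift.
- MeMgBr/CeCl3 adds to 6 and should give the tertiary alcohol 6-methoxy-4-(methoxymethoxy)-2,2,3-trimethyl-2,3-dihydro-1-benzofuran-3-ol F1.
- With PPTS, F1 loses water to the only possible olefin, 6-methoxy-4-(methoxymethoxy)-2,2-dimethyl-3-methylidene-2,3-dihydro-1-benzofuran F2.
- OsO4/NMO gives the diol 3-(hydroxymethyl)-6-methoxy-4-(methoxymethoxy)-2,2-dimethyl-2,3-dihydro-1-benzofuran-3-ol F3.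
- MsCl/collidine gives the primary sulfonate [3-hydroxy-6-methoxy-4-(methoxymethoxy)-2,2-dimethyl-2,3-dihydro-1-benzofuran-3-yl]methyl methanesulfonate F4.
- Et3Al in CH2Cl2 at −78 °C triggers the pinacol-type 1,2-aryl shift of a β-mesyloxy alcohol. This gives the ring-enlarged ketone 7-methoxy-5-(methoxymethoxy)-2,2-dimethylchroman-3-one F5.
- KHMDS and PhNTf2 convert F5 into 10.

**Step 7.**
- Risk: low conversion and poor facial selectivity, because the olefin sits next to the quaternary C2.
- The fallback sets out from 11 and comes back at 12. It replaces catalytic induction by a classical resolution.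
- H2 over Pd/C gives the racemic ester ethyl [7-methoxy-5-(methoxymethoxy)-2,2-dimethyl-3,4-dihydro-2H-chromen-3-yl]acetate F6.
- LiOH gives the racemic acid [7-methoxy-5-(methoxymethoxy)-2,2-dimethyl-3,4-dihydro-2H-chromen-3-yl]acetic acid F7.
- DCC/DMAP with (S)-4-benzyloxazolidin-2-one gives two imides: (4S)-4-benzyl-3-{[(3S)-7-methoxy-5-(methoxymethoxy)-2,2-dimethyl-3,4-dihydro-2H-chromen-3-yl]acetyl}oxazolidin-2-one F8 and its (3R) diastereomer (4S)-4-benzyl-3-{[(3R)-7-methoxy-5-(methoxymethoxy)-2,2-dimethyl-3,4-dihydro-2H-chromen-3-yl]acetyl}oxazolidin-2-one F9.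
- The imides are separated by chromatography or crystallisation.
- NaOEt in EtOH at 0 °C turns F8 into 12.

**Step 12.**
- Risk: sluggish attack of the doubly ortho-substituted aryllithium on the enamide, and competing 1,4-addition.
- The fallback sets out from 14 and comes back at 20. It builds the enone by aldol condensation instead of acyl substitution.
- The aryllithium 19 is quenched with the small electrophile N-methoxy-N-methylacetamide. This gives the methyl ketone 1-[(3R)-7-methoxy-5-(methoxymethoxy)-2,2-dimethyl-3-(3-methylbut-2-en-1-yl)-3,4-dihydro-2H-chromen-6-yl]ethanone F10.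
- A Claisen–Schmidt condensation of F10 with aldehyde 16 (KOH, EtOH) gives 20.

**Further compounds**
F1 | step 5 | 6-methoxy-4-(methoxymethoxy)-2,2,3-trimethyl-2,3-dihydro-1-benzofuran-3-ol (racemic) | COCOc1cc(OC)cc2OC(C)(C)C(C)(O)c12
F2 | step 5 | 6-methoxy-4-(methoxymethoxy)-2,2-dimethyl-3-methylidene-2,3-dihydro-1-benzofuran | COCOc1cc(OC)cc2OC(C)(C)C(=C)c12
F3 | step 5 | 3-(hydroxymethyl)-6-methoxy-4-(methoxymethoxy)-2,2-dimethyl-2,3-dihydro-1-benzofuran-3-ol (racemic) | COCOc1cc(OC)cc2OC(C)(C)C(O)(CO)c12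
F4 | step 5 | [3-hydroxy-6-methoxy-4-(methoxymethoxy)-2,2-dimethyl-2,3-dihydro-1-benzofuran-3-yl]methyl methanesulfonate (racemic) | COCOc1cc(OC)cc2OC(C)(C)C(O)(COS(C)(=O)=O)c12
F5 | step 5 | 7-methoxy-5-(methoxymethoxy)-2,2-dimethylchroman-3-one | COCOc1cc(OC)cc2OC(C)(C)C(=O)Cc12
F6 | step 7 | ethyl [7-methoxy-5-(methoxymethoxy)-2,2-dimethyl-3,4-dihydro-2H-chromen-3-yl]acetate (racemic) | COCOc1cc(OC)cc2c1CC(CC(=O)OCC)C(C)(C)O2
F7 | step 7 | [7-methoxy-5-(methoxymethoxy)-2,2-dimethyl-3,4-dihydro-2H-chromen-3-yl]acetic acid (racemic) | COCOc1cc(OC)cc2c1CC(CC(=O)O)C(C)(C)O2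
F8 | step 7 | (4S)-4-benzyl-3-{[(3S)-7-methoxy-5-(methoxymethoxy)-2,2-dimethyl-3,4-dihydro-2H-chromen-3-yl]acetyl}oxazolidin-2-one | COCOc1cc(OC)cc2c1C[C@@H](CC(=O)N1C(=O)OC[C@@H]1Cc1ccccc1)C(C)(C)O2
F9 | step 7 | (4S)-4-benzyl-3-{[(3R)-7-methoxy-5-(methoxymethoxy)-2,2-dimethyl-3,4-dihydro-2H-chromen-3-yl]acetyl}oxazolidin-2-one | COCOc1cc(OC)cc2c1C[C@H](CC(=O)N1C(=O)OC[C@@H]1Cc1ccccc1)C(C)(C)O2
F10 | step 12 | 1-[(3R)-7-methoxy-5-(methoxymethoxy)-2,2-dimethyl-3-(3-methylbut-2-en-1-yl)-3,4-dihydro-2H-chromen-6-yl]ethanone | COCOc1c(C(C)=O)c(OC)cc2c1C[C@@H](CC=C(C)C)C(C)(C)O2
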